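## Analysis of the target

Compound 12 is a 1-aryl-1,2,3,4-tetrahydronaphthalene: aromatic ring A (C4a, C5–C8, C8a) is fused to the saturated ring B (C1–C4), and C1 carries a 4-hydroxy-3-methoxyphenyl (guaiacyl) ring. The same atom numbers are used below for the corresponding atoms of all earlier compounds. Ring A is pentasubstituted: only C5 is CH, C6 and C8 carry methoxy groups, C7 between them carries the free hydroxyl, and the C8 methoxy lies peri to C1. Ring B holds three contiguous stereocentres, C1 (S), C2 (R) and C3 (R). Decoded, this means 1,2-trans and 2,3-trans, with the aryl group and the C3 hydroxymethyl on one face and the C2 hydroxymethyl on the other; C4 is a plain benzylic CH2. The sensitive groups are two free phenols and two primary alcohols. The guaiacyl phenol is para to the C1 methine, so oxidation would pass through a quinone methide and erase C1. The difficulty is that C1 is a diarylmethine wedged between the C8 methoxy, the guaiacyl ring and C2, so arene substitution at C1 is hindered, and that three stereocentres must be set in the absolute sense on a ring with no heteroatom to steer them. The strategy rests on one feature: C1 and C4 are both benzylic and sit on the adjacent ring A carbons C8a and C4a. Ring B is therefore an ortho-quinodimethane of ring A plus the two-carbon unit C2–C3, and the trans relationship at C2/C3 is that of an (E)-alkene.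

## Retrosynthetic reasoning

**12 back to 11.** No skeletal bond is cut; the two hydroxymethyl groups are taken back to carboxylic esters (diester 11). This turns C2 and C3 into the carbons of an electron-poor alkene and gives the ester alkyl groups as the place for a chiral alcohol. The forward step is a hydride reduction that must leave C2 and C3 untouched.

**11 back to 10.** The C1–H bond is taken back to C1–OH and the two phenols to benzyl ethers (carbinol 10). A C1 carbinol is what a diaryl ketone carbon becomes when it serves as a diene terminus. Benzyl is chosen because free phenols quench excited aryl ketones and because the same hydrogenolysis removes both the benzyl groups and the C1 hydroxyl. The forward step must replace the hydroxyl by hydrogen with retention on a nickel surface. In 10 the hydroxyl is cis to the C2 ester, so the aryl group is already trans to it.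

**10 back to 5 and 8 (through 9).** The bonds C1–C2 and C3–C4 are cut. Both join a benzylic carbon of ring A to the C2–C3 unit, so the cut leaves dienol 9 and the (E)-butenedioate 8; the stable form of 9 is ketone 5 with an ortho methyl group. Cutting C1–C8a or C1–aryl instead would require electrophilic substitution next to the C8 methoxy, and cutting C2–C3 would leave two separate stereocentres to control.

- What is gained: ring B, two C–C bonds and all three stereocentres in one step, the C2/C3 trans relationship from alkene geometry, and no regiochemical question because 8 is C2-symmetric.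
- What the forward reaction must do: generate 9 by light with the hydroxyl turned outward, add 8 with the C2 ester under the diene (endo), and do so on one face of 8.
- Why lactate esters: face control by fumarates of simple terpene alcohols depends on a strong Lewis acid locking the enoate, and such an acid cannot be present beside a photochemically made dienol. An α-acyloxy ester offers a second carbonyl for hydrogen bonding to the dienol hydroxyl without additives. It also has no benzylic C–O bond that the later hydrogenolysis would cleave.

**5 back to 2 and 4.** The bond between the carbonyl carbon and ring A is cut. Ring A as the nucleophile (arene 2) has only one kind of free position, ortho to the methyl group and ortho/para to methoxy groups. The opposite polarity would need a 2,6-disubstituted benzoic acid derivative and a regioselective substitution on a guaiacyl ether. The forward step is a Friedel–Crafts acylation with acid chloride 4 that must not cleave aryl ethers.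

**2, 4 and 8 back to bought materials.** Arene 2 comes from phenol 1 by O-benzylation, acid chloride 4 from acid 3, and diester 8 from diacid chloride 6 and two molecules of hydroxy ester 7.

## Alternatives that were turned down

**Alternative 1:** Disconnection at C2–C3 and C1–C8a. Both arylpropenoate halves are hung as esters on one C2-symmetric chiral 1,2-diaryl glycol of the required handedness, giving the mixed diester A2.

- Forward key step: FeCl3 or Ag2O oxidises both phenols and the radicals couple at C2–C3 inside the tether. The syringyl half re-aromatises by proton loss (creating C3=C4) and its ring attacks the quinone methide carbon C1 of the guaiacyl half, closing ring B to the eight-membered dilactone A1.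
- For it: two skeletal bonds and ring B from unprotected phenols in one operation; a very short precursor synthesis; no deoxygenation at C1; reductive removal of the tether gives the diol directly.
- Against it for this target: the two halves differ, so the cascade can choose the wrong ring as ring A (guaiacyl ring attacking the syringyl quinone methide, a constitutional isomer). The guaiacyl radical also has a free position ortho to its oxygen, which opens other coupling modes. A1 still carries C3=C4, so C3 must be set later by reducing a conjugated trisubstituted alkene trans to C2 under substrate control, and the dihydronaphthalene is one oxidation away from the fully aromatic naphthalene.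
- Comparison: Alternative 1 is stronger in step count. The chosen route offers instead an unambiguous ring assignment (ring A is the arene that carries the methyl group in 5), C2/C3 trans taken directly from the geometry of 8, and no late alkene reduction.

**Alternative 2:** Disconnection at C1–C8a and at the C1–guaiacyl bond. C1 becomes the aldehyde carbon of the open-chain aldehyde A4, and the guaiacyl ring comes from guaiacol A5 itself.

- Forward key step: BF3·OEt2 or Bi(OTf)3 activates the aldehyde, and the syringyl ring closes ring B by intramolecular hydroxyalkylation. The resulting benzylic carbinol ionises to a cation stabilised by the ortho and para methoxy groups of ring A, and A5 captures it para to its hydroxyl, giving the bis(pivalate) A3. Ester cleavage would complete the synthesis.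
- For it: highly convergent; A5 is used unprotected; the C1–aryl bond is formed directly with no hydroxyl to remove; the C1 configuration follows from attack anti to the C2 substituent.
- Against it: the stereochemical work is hidden in A4. Its two adjacent stereocentres must be made enantiopure in a separate sequence, and C2 is α to the aldehyde and can epimerise under the Lewis acid. The C1 cation lies beside the peri C8 methoxy, so intermolecular arylation competes with proton loss from C2. A5 can also react at more than one position or add twice to the aldehyde before ring closure.
- Comparison: Alternative 2 is stronger at C1. The chosen route is shorter overall and sets C2 and C3 in the key step from a symmetric dienophile and a cheap chiral alcohol, not in a prior multi-step sequence.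

**Alternative 3:** Disconnection of ring A at C4a–C5 and C8–C8a. Ring A is built last from the cyclohexenylstannane A7, which already holds C1–C3, and 4-chloro-2,3-dimethoxycyclobutenone A8.

- Forward key step: a Stille-type coupling under a zerovalent palladium catalyst such as Pd(PPh3)4 forms C4a–C5. On warming, electrocyclic opening of the four-membered ring to a ketene and 6π closure form C8–C8a, and tautomerisation gives phenol A6.
- For it: the crowded pentasubstituted ring A is assembled with certain regiochemistry under neutral conditions, with no electrophilic substitution on a hindered arene.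
- Against it: the ketene carbon becomes the phenolic carbon, so A6 has the free hydroxyl at C8 and a methyl ether at C7, the reverse of the target. Correction needs methylation at C8 and selective cleavage of one of four aryl methyl ethers, or a cyclobutenone with two different alkoxy groups that is harder to make. None of the three stereocentres is made in the key step. A7 needs a long enantioselective synthesis, and its C1 is both allylic and benzylic and can be lost by double-bond migration. Stoichiometric tin waste is produced.
- Comparison: Alternative 3 is stronger only in the certainty of the ring A pattern. The chosen route does not need this, because phenol 1 already has the pattern, and it is much shorter and creates the stereocentres in its key step.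

Key step: step 5

Assumption: the (S)-lactate esters are taken to expose the Re,Re face of 8 to the dienol (the sense that gives 2S,3R in 10); if the opposite face reacts, methyl (R)-lactate replaces 7 and nothing else changes.

## Route

Step 1
Reactants: 1 2,6-dimethoxy-4-methylphenol
Product: 2 2-(benzyloxy)-1,3-dimethoxy-5-methylbenzene
Conditions: BnBr, K2CO3, DMF, 60 °C
Reagents that add atoms: benzyl bromide, BrCc1ccccc1
Why: Williamson ether synthesis on a phenol that K2CO3 deprotonates readily; the benzyl ether masks the O–H bond that would quench the excited ketone in step 5 and is removed on nickel in step 6.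

Step 2
Reactants: 3 4-(benzyloxy)-3-methoxybenzoic acid
Product: 4 4-(benzyloxy)-3-methoxybenzoyl chloride
Conditions: (COCl)2, cat. DMF, CH2Cl2, 0 °C → rt; evaporate, use crude
Reagents that add atoms: oxalyl chloride, ClC(=O)C(=O)Cl
Why: Acid chloride formation through the chloroiminium catalyst; the aryl ethers are inert and all by-products are gases.

Step 3
Reactants: 2 2-(benzyloxy)-1,3-dimethoxy-5-methylbenzene; 4 4-(benzyloxy)-3-methoxybenzoyl chloride
Product: 5 [4-(benzyloxy)-3-methoxyphenyl][3-(benzyloxy)-2,4-dimethoxy-6-methylphenyl]methanone
Conditions: SnCl4 (1.2 equiv), CH2Cl2, −20 → 0 °C; cold aq. HCl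
Reagents that add atoms: none
Why: Friedel–Crafts acylation; 2 has one kind of free ring position (two equivalent sites, each ortho to the methyl group, ortho to one methoxy and para to the other), so regiochemistry is not in question. SnCl4 is chosen as a mild Lewis acid to spare the methyl and benzyl ethers, and the twisted, deactivated ketone should not react a second time.

Step 4
Reactants: 6 fumaryl chloride; 7 methyl (2S)-2-hydroxypropanoate (2 equiv)
Product: 8 bis[(2S)-1-methoxy-1-oxopropan-2-yl] (2E)-but-2-enedioate
Conditions: pyridine (2.2 equiv), CH2Cl2, −10 °C → rt
Reagents that add atoms: none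
Why: Acylation of the secondary hydroxyl by the diacid chloride; the C–O bond at the lactate stereocentre is not broken and the (E) geometry is retained.

Step 5
Reactants: 5 [4-(benzyloxy)-3-methoxyphenyl][3-(benzyloxy)-2,4-dimethoxy-6-methylphenyl]methanone; 8 bis[(2S)-1-methoxy-1-oxopropan-2-yl] (2E)-but-2-enedioate
Product: 10 bis[(2S)-1-methoxy-1-oxopropan-2-yl] (1R,2S,3R)-7-(benzyloxy)-1-[4-(benzyloxy)-3-methoxyphenyl]-1-hydroxy-6,8-dimethoxy-1,2,3,4-tetrahydronaphthalene-2,3-dicarboxylate, via hydroxy-ortho-quinodimethane 9 (not isolated)
Conditions: hν (365 nm LED), 8 (3 equiv), degassed PhMe, 20 °C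
Reagents that add atoms: none
Why: Excitation of 5 and intersystem crossing give the triplet, whose oxygen takes a hydrogen from the ortho methyl group through a six-membered transition state (1,5-hydrogen transfer, faster than abstraction from the ortho methoxy group, which needs a seven-membered one); the biradical relaxes to dienol 9, and the isomer with the hydroxyl turned inward returns to 5 by a 1,5-hydrogen shift. The closest known reaction type is the photoenolisation/Diels–Alder trapping of ortho-alkyl aryl ketone dienols by fumarates, including additions of hydroxy-ortho-quinodimethanes to fumarates of chiral α-hydroxy esters. Ring B closes in a suprafacial [4+2] cycloaddition in which C1–C2 and C3–C4 form together and ring A regains its aromaticity. C2 and C3 are fixed trans by the (E) geometry of 8, which a concerted addition carries over unchanged. C1 is set relative to C2 by the diene geometry and the endo orientation: the outward hydroxyl and the ester lying under the diene end up cis, helped by an O–H···O=C hydrogen bond, so the aryl group is trans to the C2 ester. The absolute sense comes from the (S)-lactate groups, which place a methyl group on one face of the enoate and a methoxycarbonyl group on the other, and the Re,Re face has to react. The step needs endo selectivity at the C1 end and face selectivity but no regioselectivity, because 8 is C2-symmetric. The benzyl ethers keep phenolic O–H bonds out of the reaction, and neither 8 nor 10 absorbs at 365 nm.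

Step 6
Reactants: 10 bis[(2S)-1-methoxy-1-oxopropan-2-yl] (1R,2S,3R)-7-(benzyloxy)-1-[4-(benzyloxy)-3-methoxyphenyl]-1-hydroxy-6,8-dimethoxy-1,2,3,4-tetrahydronaphthalene-2,3-dicarboxylate
Product: 11 bis[(2S)-1-methoxy-1-oxopropan-2-yl] (1S,2R,3R)-7-hydroxy-1-(4-hydroxy-3-methoxyphenyl)-6,8-dimethoxy-1,2,3,4-tetrahydronaphthalene-2,3-dicarboxylate
Conditions: skeletal Ni (W-2 type, washed neutral), H2 (3 atm), EtOH, 25–50 °C
Reagents that add atoms: none
Why: Heterogeneous hydrogenolysis of benzylic C–O bonds; on nickel a tertiary benzylic hydroxyl binds the surface and is replaced by hydrogen from the same face, i.e. with retention (palladium gives inversion), so C1 becomes S with the aryl group trans to the C2 ester. The two aryl benzyl ethers are cleaved in the same operation; esters, aryl methyl ethers, C2 and C3 should be untouched on a neutral catalyst.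

Step 7
Reactants: 11 bis[(2S)-1-methoxy-1-oxopropan-2-yl] (1S,2R,3R)-7-hydroxy-1-(4-hydroxy-3-methoxyphenyl)-6,8-dimethoxy-1,2,3,4-tetrahydronaphthalene-2,3-dicarboxylate
Product: 12 (+)-8-methoxyisolariciresinol, (1S,2R,3R)-7-hydroxy-1-(4-hydroxy-3-methoxyphenyl)-2,3-bis(hydroxymethyl)-6,8-dimethoxy-1,2,3,4-tetrahydronaphthalene
Conditions: LiAlH4 (excess), THF, 0 → 40 °C; then 1 M HCl
Reagents that add atoms: none
Why: Hydride reduction of all four ester carbonyls; the ring esters become the two hydroxymethyl groups without change at C2 or C3, the phenols are carried as aluminium phenoxides and freed on acidification, and the lactate residues leave as water-soluble propane-1,2-diol and methanol.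

## Compound list

1 | 2,6-dimethoxy-4-methylphenol | Cc1cc(OC)c(O)c(OC)c1 | starting material
2 | 2-(benzyloxy)-1,3-dimethoxy-5-methylbenzene | Cc1cc(OC)c(OCc2ccccc2)c(OC)c1 | intermediate
3 | 4-(benzyloxy)-3-methoxybenzoic acid | COc1cc(C(=O)O)ccc1OCc1ccccc1 | starting material
4 | 4-(benzyloxy)-3-methoxybenzoyl chloride | COc1cc(C(=O)Cl)ccc1OCc1ccccc1 | intermediate
5 | [4-(benzyloxy)-3-methoxyphenyl][3-(benzyloxy)-2,4-dimethoxy-6-methylphenyl]methanone | COc1cc(C(=O)c2c(C)cc(OC)c(OCc3ccccc3)c2OC)ccc1OCc1ccccc1 | intermediate
6 | fumaryl chloride, (2E)-but-2-enedioyl dichloride | ClC(=O)/C=C/C(=O)Cl | starting material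
7 | methyl (2S)-2-hydroxypropanoate, methyl (S)-lactate | C[C@H](O)C(=O)OC | starting material
8 | bis[(2S)-1-methoxy-1-oxopropan-2-yl] (2E)-but-2-enedioate | COC(=O)[C@H](C)OC(=O)/C=C/C(=O)O[C@@H](C)C(=O)OC | intermediate
9 | hydroxy-ortho-quinodimethane: [4-(benzyloxy)-3-methoxyphenyl][3-(benzyloxy)-2,4-dimethoxy-6-methylidenecyclohexa-2,4-dien-1-ylidene]methanol, hydroxyl outward (on the side of the C8 methoxy, formally Z), aryl inward | C=C1C=C(OC)C(OCc2ccccc2)=C(OC)/C1=C(\O)c1ccc(OCc2ccccc2)c(OC)c1 | intermediate (not isolated)
10 | bis[(2S)-1-methoxy-1-oxopropan-2-yl] (1R,2S,3R)-7-(benzyloxy)-1-[4-(benzyloxy)-3-methoxyphenyl]-1-hydroxy-6,8-dimethoxy-1,2,3,4-tetrahydronaphthalene-2,3-dicarboxylate | COc1cc([C@@]2(O)c3c(cc(OC)c(OCc4ccccc4)c3OC)C[C@@H](C(=O)O[C@@H](C)C(=O)OC)[C@@H]2C(=O)O[C@@H](C)C(=O)OC)ccc1OCc1ccccc1 | intermediate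
11 | bis[(2S)-1-methoxy-1-oxopropan-2-yl] (1S,2R,3R)-7-hydroxy-1-(4-hydroxy-3-methoxyphenyl)-6,8-dimethoxy-1,2,3,4-tetrahydronaphthalene-2,3-dicarboxylate | COc1cc([C@H]2c3c(cc(OC)c(O)c3OC)C[C@@H](C(=O)O[C@@H](C)C(=O)OC)[C@@H]2C(=O)O[C@@H](C)C(=O)OC)ccc1O | intermediate
12 | (+)-8-methoxyisolariciresinol, (1S,2R,3R)-7-hydroxy-1-(4-hydroxy-3-methoxyphenyl)-2,3-bis(hydroxymethyl)-6,8-dimethoxy-1,2,3,4-tetrahydronaphthalene | COc1cc([C@H]2c3c(cc(OC)c(O)c3OC)C[C@@H](CO)[C@@H]2CO)ccc1O | target

## Step count and least certain steps

Total step count: 7. Longest linear sequence: 5 steps (steps 1, 3, 5, 6, 7; the branch from 3 through steps 2, 3, 5, 6, 7 is equally long).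

**Step 5 (key step).**
- What may go wrong: bond formation at C1, which becomes a fully substituted carbon between the inward aryl group and the peri methoxy, may be slower than the other exits of the dienol (closure to a four-membered ring, return to the ketone). The excited ketone may then pass its triplet energy to the dienophile and isomerise it to the (Z)-diester, which leads to cis-2,3 adducts. Facial discrimination may also be incomplete, because the outward hydroxyl can hydrogen-bond to the C8 methoxy and not to a lactate carbonyl. The resulting diastereomers of 10 should be separable, and the opposite sense is met by the (R)-lactate.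
- Fallback: make the diene thermally so that the dienophile never sees light. Setting out from 5, irradiation at 365 nm without a trap should close dienol 9 to 4-(benzyloxy)-7-[4-(benzyloxy)-3-methoxyphenyl]-3,5-dimethoxybicyclo[4.2.0]octa-1,3,5-trien-7-ol F1 (racemic; its stereocentre is destroyed on reopening). Heating F1 with 8 in toluene at about 100 °C in the dark opens the four-membered ring with the hydroxyl rotating outward, and the same dienol adds to 8 and comes back to the route at 10. The higher temperature may cost some face selectivity.

**Step 6.**
- What may go wrong: C–O cleavage at the crowded tertiary carbinol may be slow. Forcing conditions then invite dehydration of the β-hydroxy ester followed by cis addition of hydrogen (wrong C1/C2 relationship), retro-aldol opening by residual alkali on the catalyst, or partial loss of retention.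
- Fallback: change the order of events. Setting out from 10, LiAlH4 in THF should give (1R,2R,3R)-7-(benzyloxy)-1-[4-(benzyloxy)-3-methoxyphenyl]-2,3-bis(hydroxymethyl)-6,8-dimethoxy-1,2,3,4-tetrahydronaphthalen-1-ol F2, which no longer has an ester to enolise, eliminate or fragment. In F2 the C2 hydroxymethyl lies on the same face as the C1 hydroxyl and can hold that face on the metal. Hydrogenolysis of F2 over skeletal Ni and H2 then removes the C1 hydroxyl and both benzyl groups and comes back to the route at 12.

**Step 3.**
- What may go wrong: the Lewis acid may cleave an ether (the methoxy group ortho to the new carbonyl through a chelate, or a benzyl ether), or attack at the position between methyl and methoxy may be sluggish.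
- Fallback: form the same bond with an aryllithium. Setting out from 2, NBS in MeCN should give 2-(benzyloxy)-4-bromo-1,3-dimethoxy-5-methylbenzene F3. Bromine–lithium exchange with n-BuLi in THF at −78 °C and addition to bought 4-(benzyloxy)-3-methoxybenzaldehyde F4 should give [4-(benzyloxy)-3-methoxyphenyl][3-(benzyloxy)-2,4-dimethoxy-6-methylphenyl]methanol F5 (racemic). Oxidation of F5 with MnO2 in CH2Cl2 comes back to the route at 5.

## Further compounds

F1 | step 5 | 4-(benzyloxy)-7-[4-(benzyloxy)-3-methoxyphenyl]-3,5-dimethoxybicyclo[4.2.0]octa-1,3,5-trien-7-ol (racemic) | COc1cc(C2(O)Cc3cc(OC)c(OCc4ccccc4)c(OC)c32)ccc1OCc1ccccc1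
F2 | step 6 | (1R,2R,3R)-7-(benzyloxy)-1-[4-(benzyloxy)-3-methoxyphenyl]-2,3-bis(hydroxymethyl)-6,8-dimethoxy-1,2,3,4-tetrahydronaphthalen-1-ol | COc1cc([C@@]2(O)c3c(cc(OC)c(OCc4ccccc4)c3OC)C[C@@H](CO)[C@@H]2CO)ccc1OCc1ccccc1
F3 | step 3 | 2-(benzyloxy)-4-bromo-1,3-dimethoxy-5-methylbenzene | Cc1cc(OC)c(OCc2ccccc2)c(OC)c1Br
F4 | step 3 | 4-(benzyloxy)-3-methoxybenzaldehyde (bought) | COc1cc(C=O)ccc1OCc1ccccc1
F5 | step 3 | [4-(benzyloxy)-3-methoxyphenyl][3-(benzyloxy)-2,4-dimethoxy-6-methylphenyl]methanol (racemic) | COc1cc(C(O)c2c(C)cc(OC)c(OCc3ccccc3)c2OC)ccc1OCc1ccccc1
A1 | alternative 1 | tethered trans-7-hydroxy-1-(4-hydroxy-3-methoxyphenyl)-6,8-dimethoxy-1,2-dihydronaphthalene-2,3-dicarboxylate, eight-membered dilactone with threo-1,2-diphenylethane-1,2-diol (one enantiomer; hand of the diol not drawn here or in A2), C3=C4 double bond | COc1cc([C@H]2c3c(cc(OC)c(O)c3OC)C=C3C(=O)OC(c4ccccc4)C(c4ccccc4)OC(=O)[C@H]23)ccc1O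
A2 | alternative 1 | threo-1,2-diphenylethane-1,2-diyl (E)-3-(4-hydroxy-3-methoxyphenyl)prop-2-enoate (E)-3-(4-hydroxy-3,5-dimethoxyphenyl)prop-2-enoate (mixed diester) | COc1cc(/C=C/C(=O)OC(c2ccccc2)C(c2ccccc2)OC(=O)/C=C/c2cc(OC)c(O)c(OC)c2)ccc1O
A3 | alternative 2 | bis(pivalate) of the target, [(1S,2R,3R)-7-hydroxy-1-(4-hydroxy-3-methoxyphenyl)-6,8-dimethoxy-1,2,3,4-tetrahydronaphthalene-2,3-diyl]bis(methylene) bis(2,2-dimethylpropanoate) | COc1cc([C@H]2c3c(cc(OC)c(O)c3OC)C[C@@H](COC(=O)C(C)(C)C)[C@@H]2COC(=O)C(C)(C)C)ccc1O
A4 | alternative 2 | (2R,3R)-2-formyl-3-[(4-hydroxy-3,5-dimethoxyphenyl)methyl]butane-1,4-diyl bis(2,2-dimethylpropanoate) | O=C[C@@H](COC(=O)C(C)(C)C)[C@H](COC(=O)C(C)(C)C)Cc1cc(OC)c(O)c(OC)c1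
A5 | alternative 2 | guaiacol, 2-methoxyphenol | COc1ccccc1O
A6 | alternative 3 | (1S,2R,3R)-1-[4-(benzyloxy)-3-methoxyphenyl]-2,3-bis[(benzyloxy)methyl]-6,7-dimethoxy-1,2,3,4-tetrahydronaphthalen-8-ol (numbering of the target) | COc1cc([C@H]2c3c(cc(OC)c(OC)c3O)C[C@@H](COCc4ccccc4)[C@@H]2COCc2ccccc2)ccc1OCc1ccccc1
A7 | alternative 3 | tributyl{(3R,4R,5R)-3-[4-(benzyloxy)-3-methoxyphenyl]-4,5-bis[(benzyloxy)methyl]cyclohex-1-en-1-yl}stannane | COc1cc([C@H]2C=C([Sn](CCCC)(CCCC)CCCC)C[C@@H](COCc3ccccc3)[C@@H]2COCc2ccccc2)ccc1OCc1ccccc1
A8 | alternative 3 | 4-chloro-2,3-dimethoxycyclobut-2-en-1-one (racemic) | COC1=C(OC)C(Cl)C1=O
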